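**Strategy.** Ring A is cut across C2–C3 and C5–C10 into two achiral pieces. The locally symmetric CH2–C(CH3)2–CH2 unit C3–C4–C5 is held, together with C6, in 3,3-dimethylcyclobutan-1-ol. C2–C1–C10 with its methyl, C9, C11 and the future C8 lies in a vinyl-substituted alkylidene Meldrum's acid. In one operation, strain-driven β-scission of the cyclobutyloxy radical gives a C3 radical that adds to C2 and frees the C6 aldehyde, whose enamine then closes ring A by Michael addition of C5 to C10, setting the quaternary C10 and C5. Ring B is closed afterwards on an ynone; C6 and C9 follow by substrate control.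

Key step: step 3

Remark: positions follow drimane numbering (ring A = C1–C5 and C10; ring B = C5–C10; C11 on C9, C12 on C8; α/β relative to the β C10 methyl), and the target is handled as the open aldehyde–acid drawn, which may equilibrate with its cyclic lactol form.

Step 1
Reactants: 1 2,2-dimethyl-1,3-dioxane-4,6-dione (Meldrum's acid); 2 trimethyl orthoacetate
Product: 3 5-(1-methoxyethylidene)-2,2-dimethyl-1,3-dioxane-4,6-dione
Conditions: neat MeC(OMe)3 (4 equiv), 100 °C, MeOH distilled off
Reagents that add atoms: none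
Why: Knoevenagel-type condensation of the acidic methylene with the orthoester should give the β-methoxy alkylidene, whose β-carbon becomes C10 and whose methyl becomes the C10 methyl.

Step 2
Reactants: 3 5-(1-methoxyethylidene)-2,2-dimethyl-1,3-dioxane-4,6-dione; 4 vinylmagnesium bromide
Product: 5 5-(but-3-en-2-ylidene)-2,2-dimethyl-1,3-dioxane-4,6-dione
Conditions: CH2=CHMgBr (1.05 equiv), CuBr·SMe2 (5 mol %), THF, −78 °C; aq. NH4Cl
Reagents that add atoms: none
Why: Conjugate addition–elimination (vinylogous acyl substitution) at the β-carbon should exchange methoxide for vinyl and so install C1=C2, with low temperature and one equivalent of nucleophile guarding against a second addition.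

Step 3
Reactants: 6 3,3-dimethylcyclobutan-1-ol (1.5 equiv); 5 5-(but-3-en-2-ylidene)-2,2-dimethyl-1,3-dioxane-4,6-dione
Product: 8 5-[(1S,2S)-2-formyl-1,3,3-trimethylcyclohexyl]-2,2-dimethyl-1,3-dioxane-4,6-dione, via open-chain aldehyde 7 (not isolated)
Conditions: CeCl3 (5 mol %), nBu4NCl (15 mol %), MeCN, 400 nm LEDs, 25 °C; then (R)-α,α-diphenylprolinol trimethylsilyl ether (20 mol %), PhCO2H (20 mol %), 25 °C
Reagents that add atoms: none
Why: Proposed new method: photolysis of the cerium alkoxide of 6 (tetravalent cerium, ligand-to-metal charge transfer) should give the cyclobutyloxy radical, whose strain-driven β-scission of either of the two equivalent C–C bonds unmasks the C6 aldehyde and a primary C3 radical that adds to the unsubstituted diene terminus C2 of 5 (1,6-Giese addition); the Meldrum's-stabilised allyl radical is then reduced by trivalent cerium and protonated to 7, which closes a redox-neutral cycle. In the second stage the enamine of 7 attacks C10 through C5 in a 6-exo-trig Michael addition that closes ring A. The closest known reaction types are the cerium-photocatalysed ring-opening Giese addition of cycloalkanols to electron-poor alkenes and the aminocatalytic intramolecular Michael addition of aldehydes to alkylidene 1,3-dicarbonyl compounds; their merger into a formal [3+3] annulation is the new element. C5 is set by the catalyst, whose silyloxydiphenylmethyl group shields one enamine face, and C10 is relayed from C5 through the chair transition state with equatorial enamine, axial C10 methyl and C9 kept away from the axial C4 methyl, which should give the trans C6/C9 relationship (5S,10S). The step needs 1,6- over 1,4-regioselectivity in the radical addition, secured by the open CH2 terminus against the fully substituted C10, and it needs the bonds to form in this order, secured because only the aldehyde released by ring opening can form an enamine and only C5 is then within reach of C10. The hindered tertiary α-centre of 8 should not re-enter the enamine cycle, so the C5 configuration should be kept.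

Step 4
Reactants: 8 5-[(1S,2S)-2-formyl-1,3,3-trimethylcyclohexyl]-2,2-dimethyl-1,3-dioxane-4,6-dione; 9 3,3-diethoxyprop-1-yne
Product: 10 5-[(1S,2S)-2-(4,4-diethoxy-1-hydroxybut-2-yn-1-yl)-1,3,3-trimethylcyclohexyl]-2,2-dimethyl-1,3-dioxane-4,6-dione (both carbinol epimers)
Conditions: 9 (2.5 equiv), n-BuLi (2.4 equiv), THF, −78 °C; then 8, −78 to −40 °C; aq. NH4Cl; crude product used at once
Reagents that add atoms: none
Why: Acetylide addition to the aldehyde: the first equivalent should deprotonate the Meldrum's acid C–H (masking it as its enolate) and the second add to C6, bringing in C7, C8 and C12; the carbinol configuration is irrelevant because it is oxidised in step 5.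

Step 5
Reactants: 10 5-[(1S,2S)-2-(4,4-diethoxy-1-hydroxybut-2-yn-1-yl)-1,3,3-trimethylcyclohexyl]-2,2-dimethyl-1,3-dioxane-4,6-dione
Product: 12 (5S,10S)-12,12-diethoxy-6-oxodrim-7-ene-9-spiro-5'-(2',2'-dimethyl-1',3'-dioxane-4',6'-dione), via ynone 11 (not isolated)
Conditions: MnO2 (20 equiv), CH2Cl2, 25 °C; filter; Et3N (1.2 equiv), CH2Cl2, 0 to 25 °C
Reagents that add atoms: none
Why: Oxidation of the propargylic alcohol should give ynone 11, to whose β-carbon C8 the Meldrum's acid carbanion adds in a 6-endo-dig Michael addition that closes ring B with the C7=C8 bond in place, while the weak amine base should not enolise the hindered C5 so the trans ring fusion is kept.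

Step 6
Reactants: 12 (5S,10S)-12,12-diethoxy-6-oxodrim-7-ene-9-spiro-5'-(2',2'-dimethyl-1',3'-dioxane-4',6'-dione); 13 4-methoxybenzyl alcohol
Product: 15 4-methoxybenzyl (5S,10S)-12,12-diethoxy-6-oxodrim-7-en-11-oate (C9 epimers), via malonic half-ester acid 14 (not isolated)
Conditions: 13 (5 equiv), toluene, 110 °C
Reagents that add atoms: none
Why: Alcoholysis of the spiro acylal (Meldrum's acid ring opening) by the primary alcohol should release acetone and give 14, a vinylogous β-keto acid that loses CO2 on heating; the C9 configuration is left uncontrolled because C9 is planarised again in step 8.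

Step 7
Reactants: 15 4-methoxybenzyl (5S,10S)-12,12-diethoxy-6-oxodrim-7-en-11-oate
Product: 16 4-methoxybenzyl (5S,6R,10S)-12,12-diethoxy-6-hydroxydrim-7-en-11-oate (C9 epimers)
Conditions: NaBH4, CeCl3·7H2O, MeOH, −40 °C
Reagents that add atoms: none
Why: Luche 1,2-reduction in which hydride should enter from the α face, away from the axial C10 and C4 β-methyl groups, to give the 6β (6R) alcohol and fix C5.

Step 8
Reactants: 16 4-methoxybenzyl (5S,6R,10S)-12,12-diethoxy-6-hydroxydrim-7-en-11-oate
Product: 17 4-methoxybenzyl (5S,6R,9S,10S)-12,12-diethoxy-6,9-dihydroxydrim-7-en-11-oate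
Conditions: KN(SiMe3)2 (2.4 equiv), THF, −78 °C; 2-(benzenesulfonyl)-3-phenyloxaziridine (1.3 equiv), −78 °C; aq. NH4Cl
Reagents that add atoms: 2-(benzenesulfonyl)-3-phenyloxaziridine, O=S(=O)(c1ccccc1)N1OC1c1ccccc1
Why: Enolate hydroxylation with an N-sulfonyloxaziridine: after deprotonation of the hydroxyl and of C9–H, oxygen transfer to the α-carbon of the ester dienolate should occur at C9 from the α face, anti to the axial C10 methyl and the 6β-alkoxide, so that both C9 epimers of 16 converge on the 9α-hydroxy (9S) ester.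

Step 9
Reactants: 18 (2E,4E)-hexa-2,4-dienal; 19 malonic acid
Product: 21 (2E,4E,6E)-octa-2,4,6-trienoic acid, via dienylidenemalonic acid 20 (not isolated)
Conditions: pyridine, piperidine (cat.), 90 °C
Reagents that add atoms: none
Why: Doebner–Knoevenagel condensation in which decarboxylation of 20 should give the new alkene with E geometry while the existing E,E-diene is untouched.

Step 10
Reactants: 17 4-methoxybenzyl (5S,6R,9S,10S)-12,12-diethoxy-6,9-dihydroxydrim-7-en-11-oate; 21 (2E,4E,6E)-octa-2,4,6-trienoic acid
Product: 23 4-methoxybenzyl (5S,6R,9S,10S)-12,12-diethoxy-9-hydroxy-6-[(2E,4E,6E)-octa-2,4,6-trienoyloxy]drim-7-en-11-oate, via mixed anhydride 22 (not isolated)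
Conditions: 21 (1.5 equiv), 2,4,6-Cl3C6H2COCl, Et3N, THF, 25 °C; then 17, DMAP, toluene, 25 to 50 °C
Reagents that add atoms: none
Why: Yamaguchi esterification in which the secondary allylic 6β-hydroxyl should be acylated while the tertiary, neopentyl 9-hydroxyl stays free; no stereocentre is touched.

Step 11
Reactants: 23 4-methoxybenzyl (5S,6R,9S,10S)-12,12-diethoxy-9-hydroxy-6-[(2E,4E,6E)-octa-2,4,6-trienoyloxy]drim-7-en-11-oate
Product: 24 ustusoic acid B
Conditions: CF3CO2H/CH2Cl2/H2O (10:40:1), anisole (5 equiv), 0 °C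
Reagents that add atoms: water, O
Why: Acidolysis of the 4-methoxybenzyl ester (benzyl cation trapped by anisole) and hydrolysis of the allylic diethyl acetal should unveil the C11 acid and the C12 aldehyde in one operation, the C6 ester and C9 alcohol being deactivated towards ionisation by the adjacent enal and carboxyl groups.

**Compound list**

1 | 2,2-dimethyl-1,3-dioxane-4,6-dione (Meldrum's acid) | CC1(C)OC(=O)CC(=O)O1 | starting material
2 | trimethyl orthoacetate | CC(OC)(OC)OC | starting material
3 | 5-(1-methoxyethylidene)-2,2-dimethyl-1,3-dioxane-4,6-dione | COC(C)=C1C(=O)OC(C)(C)OC1=O | intermediate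
4 | vinylmagnesium bromide | C=C[Mg]Br | starting material
5 | 5-(but-3-en-2-ylidene)-2,2-dimethyl-1,3-dioxane-4,6-dione | C=CC(C)=C1C(=O)OC(C)(C)OC1=O | intermediate
6 | 3,3-dimethylcyclobutan-1-ol | CC1(C)CC(O)C1 | starting material
7 | 5-(6,6-dimethyl-8-oxooctan-2-ylidene)-2,2-dimethyl-1,3-dioxane-4,6-dione (not isolated) | O=CCC(C)(C)CCCC(C)=C1C(=O)OC(C)(C)OC1=O | intermediate
8 | 5-[(1S,2S)-2-formyl-1,3,3-trimethylcyclohexyl]-2,2-dimethyl-1,3-dioxane-4,6-dione | O=C[C@H]1C(C)(C)CCC[C@]1(C)C2C(=O)OC(C)(C)OC2=O | intermediate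
9 | 3,3-diethoxyprop-1-yne | C#CC(OCC)OCC | starting material
10 | 5-[(1S,2S)-2-(4,4-diethoxy-1-hydroxybut-2-yn-1-yl)-1,3,3-trimethylcyclohexyl]-2,2-dimethyl-1,3-dioxane-4,6-dione (both carbinol epimers) | CCOC(OCC)C#CC(O)[C@H]1C(C)(C)CCC[C@]1(C)C2C(=O)OC(C)(C)OC2=O | intermediate
11 | 5-[(1S,2S)-2-(4,4-diethoxybut-2-ynoyl)-1,3,3-trimethylcyclohexyl]-2,2-dimethyl-1,3-dioxane-4,6-dione (not isolated) | CCOC(OCC)C#CC(=O)[C@H]1C(C)(C)CCC[C@]1(C)C2C(=O)OC(C)(C)OC2=O | intermediate
12 | (5S,10S)-12,12-diethoxy-6-oxodrim-7-ene in which C9 is the spiro C5 of a 2,2-dimethyl-1,3-dioxane-4,6-dione ring (5α-H, 10β-CH3) | O=C1C=C(C(OCC)OCC)C3(C(=O)OC(C)(C)OC3=O)[C@@]2(C)CCCC(C)(C)[C@H]12 | intermediate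
13 | 4-methoxybenzyl alcohol | COc1ccc(CO)cc1 | starting material
14 | (5S,10S)-12,12-diethoxy-9-[(4-methoxybenzyl)oxycarbonyl]-6-oxodrim-7-en-11-oic acid (C9 epimers, not isolated) | O=C1C=C(C(OCC)OCC)C(C(=O)O)(C(=O)OCc3ccc(OC)cc3)[C@@]2(C)CCCC(C)(C)[C@H]12 | intermediate
15 | 4-methoxybenzyl (5S,10S)-12,12-diethoxy-6-oxodrim-7-en-11-oate (C9 epimers) | O=C1C=C(C(OCC)OCC)C(C(=O)OCc3ccc(OC)cc3)[C@@]2(C)CCCC(C)(C)[C@H]12 | intermediate
16 | 4-methoxybenzyl (5S,6R,10S)-12,12-diethoxy-6-hydroxydrim-7-en-11-oate (6β-OH, C9 epimers) | O[C@@H]1C=C(C(OCC)OCC)C(C(=O)OCc3ccc(OC)cc3)[C@@]2(C)CCCC(C)(C)[C@H]12 | intermediate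
17 | 4-methoxybenzyl (5S,6R,9S,10S)-12,12-diethoxy-6,9-dihydroxydrim-7-en-11-oate (6β-OH, 9α-OH) | O[C@@H]1C=C(C(OCC)OCC)[C@](O)(C(=O)OCc3ccc(OC)cc3)[C@@]2(C)CCCC(C)(C)[C@H]12 | intermediate
18 | (2E,4E)-hexa-2,4-dienal | C/C=C/C=C/C=O | starting material
19 | malonic acid | OC(=O)CC(=O)O | starting material
20 | 2-[(2E,4E)-hexa-2,4-dien-1-ylidene]propanedioic acid (not isolated) | C/C=C/C=C/C=C(C(=O)O)C(=O)O | intermediate
21 | (2E,4E,6E)-octa-2,4,6-trienoic acid | C/C=C/C=C/C=C/C(=O)O | intermediate
22 | (2E,4E,6E)-octa-2,4,6-trienoic 2,4,6-trichlorobenzoic anhydride (not isolated) | C/C=C/C=C/C=C/C(=O)OC(=O)c1c(Cl)cc(Cl)cc1Cl | intermediate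
23 | 4-methoxybenzyl (5S,6R,9S,10S)-12,12-diethoxy-9-hydroxy-6-[(2E,4E,6E)-octa-2,4,6-trienoyloxy]drim-7-en-11-oate | C/C=C/C=C/C=C/C(=O)O[C@@H]1C=C(C(OCC)OCC)[C@](O)(C(=O)OCc3ccc(OC)cc3)[C@@]2(C)CCCC(C)(C)[C@H]12 | intermediate
24 | ustusoic acid B, (5S,6R,9S,10S)-9-hydroxy-6-[(2E,4E,6E)-octa-2,4,6-trienoyloxy]-12-oxodrim-7-en-11-oic acid | C/C=C/C=C/C=C/C(=O)O[C@@H]1C=C(C=O)[C@](O)(C(=O)O)[C@@]2(C)CCCC(C)(C)[C@H]12 | target

**Step count.** Total: 11 steps. Longest linear sequence: 10 steps (steps 1–8, 10 and 11); step 9 is a one-step side branch.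

**Steps most likely to fail**

Step 3 (carries the label). Two processes are at risk. The cerium redox cycle may stall, through chelation of cerium by the acidic 1,3-dicarbonyl adduct or through absorption of the 400 nm light by the diene. The ring closure may also run through the alternative chair with an axial enamine, which would mean poor control of the relative and therefore of the absolute configuration at C10. The fallback uses known reactions and makes the two bonds in separate operations; it sets out from 6 and 5 and comes back at 8. Hypoiodite fragmentation of 6 (PhI(OAc)2, I2, visible light, CH2Cl2; alkoxy-radical β-scission with iodine capture) should give 4-iodo-3,3-dimethylbutanal F1. Tin-free Giese addition of F1 to 5 ((Me3Si)3SiH, AIBN, toluene, 80 °C) should give 7, now isolated. Condensation of 7 with the 1-phenylethylamine antipode that leads to (1S,2S)-8 (MgSO4, CH2Cl2) gives the chiral imine F2, 5-[6,6-dimethyl-8-(1-phenylethylimino)octan-2-ylidene]-2,2-dimethyl-1,3-dioxane-4,6-dione F2. Its secondary-enamine tautomer should cyclise on warming (THF, 40 °C; Michael addition of a chiral imine) to the cyclised imine 5-{(1S,2S)-1,3,3-trimethyl-2-[(1-phenylethylimino)methyl]cyclohexyl}-2,2-dimethyl-1,3-dioxane-4,6-dione F3. The diastereomers of the cyclised imine are separated, so purity does not rest on the level of induction, and hydrolysis (aq. AcOH, THF) returns 8.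

Step 8. The oxidant may attack the dienolate at C7 (γ) instead of C9, or from the β face, and the C6 alkoxide may interfere. The fallback moves the oxygenation to the ketone stage; it sets out from 15 and comes back at 17. Deprotonation of 15 at C9 (KN(SiMe3)2, THF, −78 °C) gives the extended enolate of the enone, whose autoxidation (O2, P(OEt)3) should take place at the captodatively stabilised C9 from the α face to give 4-methoxybenzyl (5S,9S,10S)-12,12-diethoxy-9-hydroxy-6-oxodrim-7-en-11-oate F4. Luche reduction of this ketone (NaBH4, CeCl3·7H2O, MeOH) then gives 17.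

Step 6. Acyl substitution at the two neopentyl-type acylal carbonyls by a neutral alcohol may be too slow, and forcing it thermally risks loss of the C5 configuration. The fallback replaces alcoholysis by hydrolysis followed by O-alkylation of the carboxylate; it sets out from 12 and comes back at 15. The small nucleophile hydroxide (LiOH, THF/H2O, 0 °C; then 1 M HCl to pH 4) should open the acylal, and the malonic acid decarboxylates to (5S,10S)-12,12-diethoxy-6-oxodrim-7-en-11-oic acid F5. Esterification of this acid with 4-methoxybenzyl 2,2,2-trichloroacetimidate (CH2Cl2, 25 °C, no added acid) gives 15.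

**Further compounds**

F1 | step 3 | 4-iodo-3,3-dimethylbutanal | O=CCC(C)(C)CI
F2 | step 3 | 5-[6,6-dimethyl-8-(1-phenylethylimino)octan-2-ylidene]-2,2-dimethyl-1,3-dioxane-4,6-dione (one enantiomer; phenylethyl stereocentre left unspecified in the SMILES of F2 and F3) | CC(N=CCC(C)(C)CCCC(C)=C1C(=O)OC(C)(C)OC1=O)c2ccccc2
F3 | step 3 | 5-{(1S,2S)-1,3,3-trimethyl-2-[(1-phenylethylimino)methyl]cyclohexyl}-2,2-dimethyl-1,3-dioxane-4,6-dione | CC(N=C[C@H]1C(C)(C)CCC[C@]1(C)C3C(=O)OC(C)(C)OC3=O)c2ccccc2
F4 | step 8 | 4-methoxybenzyl (5S,9S,10S)-12,12-diethoxy-9-hydroxy-6-oxodrim-7-en-11-oate | O=C1C=C(C(OCC)OCC)[C@](O)(C(=O)OCc3ccc(OC)cc3)[C@@]2(C)CCCC(C)(C)[C@H]12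
F5 | step 6 | (5S,10S)-12,12-diethoxy-6-oxodrim-7-en-11-oic acid (C9 epimers) | O=C1C=C(C(OCC)OCC)C(C(=O)O)[C@@]2(C)CCCC(C)(C)[C@H]12
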